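**Plan**

1. Numbering used throughout: cyclobutane C1–C2–C8–C7; ring A (cyclohexanone) C1–C11(=O)–C10–C9(Me)–C8–C7; ring B (cycloheptane) C1–C2(Me)–C3(OAng)–C4(OiVal)–C5(OH)–C6(Me2)–C7.
2. Retrosynthesis: first the two ester C–O bonds and the C4–O/C5–O bonds (acylations, osmylation of a C4=C5 alkene), then C3–H (enone 19); next C3–C4/C4–C5 by excision of C4, which contracts ring B to a six-membered ring (C3 bonded to C5); then C6–CH3 (cuprate), C5=C6 (aldol), C7–C6 (reductive cyanation/MeLi), C1–C7 and C2–C8 together (ketene [2+2]) and C10–C11 (vinylogous aldol).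
3. Forward: an open chain is assembled from a C6 enynal and a C5 dienolate; one intramolecular vinylketene–alkene [2+2] closes the cyclobutane and ring A; ring B is closed six-membered by aldol condensation across the cis-1,3 carbons C2/C7 and is then enlarged by one carbon (C4) to the seven-membered enone.
4. Feature that permits the enlargement: in the six-membered ring B the C3 carbonyl lies between the quaternary C2 and the C5H2–C6Me2 unit, so only the C3=C5 enol ether can form; its cyclopropane (C3–C4–C5) has one internal bond whose homolysis gives a secondary C5 radical, and the resulting enone C3(=O)–C4=C5 carries exactly the three carbons to be oxygenated.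
5. Stereochemistry: C11 (catalytic asymmetric vinylogous aldol; a temporary centre, oxidised to the ketone late) steers the [2+2] through A(1,3) strain and so sets C1, C2 and C8; C7 is fixed by the ring closure, C9 by hydrogenation anti to the C2 bridge, C3 by CBS reduction, C4/C5 by osmylation anti to the C3 ester.
6. Helpers: the ethynyl group is a masked acetyl, the TMS enol ether and the cyclopropane carry the ring enlargement, the TBS ether masks the C11 ketone; they are removed in steps 9, 13 and 16–17.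

Key step: step 13

Remark on the chemistry: 11 and 12 are carried as mixtures of C7 epimers, since C7 is epimerisable next to the acyl group and only the epimer with the acyl group anti to ring A can cyclise in step 9; in 17 the cyclopropane face is left undefined because both of its stereocentres vanish in step 13.

Step 1
Reactants: 1 (E)-3-methylpent-2-en-4-yn-1-ol
Product: 2 (E)-3-methylpent-2-en-4-ynal
Conditions: MnO2, CH2Cl2, 20 °C
Reagents that add atoms: none
Why: Allylic oxidation with activated MnO2 should stop at the aldehyde and leave the E alkene and the alkyne untouched.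

Step 2
Reactants: 3 methyl 3-methylbut-2-enoate
Product: 4 tert-butyl[(1-methoxy-3-methylbuta-1,3-dien-1-yl)oxy]dimethylsilane
Conditions: LiN(iPr)2, THF, −78 °C; TBSCl, DMPU, −78 → 0 °C
Reagents that add atoms: tert-butyldimethylsilyl chloride CC(C)(C)[Si](C)(C)Cl
Why: γ-Deprotonation of the senecioate and O-silylation of the dienolate (silyl ketene acetal formation) should give the vinylogous nucleophile.

Step 3
Reactants: 2 (E)-3-methylpent-2-en-4-ynal, 4 tert-butyl[(1-methoxy-3-methylbuta-1,3-dien-1-yl)oxy]dimethylsilane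
Product: 5 methyl (5S,2E,6E)-5-hydroxy-3,7-dimethylnona-2,6-dien-8-ynoate
Conditions: SiCl4 (1.1 equiv), (S,S)-bisphosphoramide (5 mol %; two cyclic phosphoric triamide units built on (S)-N,N'-dimethyl-1,1'-binaphthalene-2,2'-diamine and joined through N,N'-dimethylpentane-1,5-diamine), iPr2NEt (10 mol %), CH2Cl2, −78 °C; aqueous work-up
Reagents that add atoms: none
Why: Catalytic asymmetric vinylogous Mukaiyama aldol addition, in which the Lewis base-activated SiCl4 binds the aldehyde and the dienolate attacks through its γ-carbon on the Si face (the (S,S) antipode is the one expected to direct to that face), should set C11 as S and give the 2E enoate.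

Step 4
Reactants: 5 methyl (5S,2E,6E)-5-hydroxy-3,7-dimethylnona-2,6-dien-8-ynoate
Product: 6 methyl (5S,2E,6E)-5-[(tert-butyldimethylsilyl)oxy]-3,7-dimethylnona-2,6-dien-8-ynoate
Conditions: TBSOTf, 2,6-lutidine, CH2Cl2, −78 → 0 °C
Reagents that add atoms: tert-butyldimethylsilyl trifluoromethanesulfonate CC(C)(C)[Si](C)(C)OS(=O)(=O)C(F)(F)F
Why: Silylation of the secondary allylic alcohol protects the future C11 ketone oxygen and provides the bulky group that later steers the cycloaddition.

Step 5
Reactants: 6 methyl (5S,2E,6E)-5-[(tert-butyldimethylsilyl)oxy]-3,7-dimethylnona-2,6-dien-8-ynoate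
Product: 7 (5S,2E,6E)-5-[(tert-butyldimethylsilyl)oxy]-3,7-dimethylnona-2,6-dien-8-ynoic acid
Conditions: LiOH, THF/MeOH/H2O, 20 °C; then aq HCl to pH 4
Reagents that add atoms: lithium hydroxide [Li+].[OH-]
Why: Saponification of the methyl ester should leave the silyl ether, the alkyne and the alkene geometry intact.

Step 6
Reactants: 7 (5S,2E,6E)-5-[(tert-butyldimethylsilyl)oxy]-3,7-dimethylnona-2,6-dien-8-ynoic acid
Product: 10 4-[(tert-butyldimethylsilyl)oxy]-7-ethynyl-7-methyl-2-methylidenebicyclo[3.1.1]heptan-6-one, via acid chloride 8 (not isolated), via vinylketene 9 (not isolated)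
Conditions: (COCl)2, DMF (cat.), CH2Cl2, 0 → 20 °C, evaporate; then slow addition to Et3N (3 equiv), PhMe (0.01 M), 110 °C
Reagents that add atoms: none
Why: Dehydrochlorination at the methyl group cis to the acyl chloride gives the vinylketene, whose carbonyl carbon (C7) attacks the less substituted alkene carbon C1 through a six-membered array while its α-carbon (C8) closes on the tertiary, propargylic C2, the known crossed intramolecular ketene–alkene [2+2] cycloaddition to bicyclo[3.1.1]heptan-6-ones; addition is suprafacial on the E alkene (methyl syn to ring A), and the C11 stereocentre keeps its hydrogen in the A(1,3)-strained position so that the ketene reaches one alkene face, which sets C1, C2 and C8.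

Step 7
Reactants: 10 4-[(tert-butyldimethylsilyl)oxy]-7-ethynyl-7-methyl-2-methylidenebicyclo[3.1.1]heptan-6-one
Product: 11 4-[(tert-butyldimethylsilyl)oxy]-7-ethynyl-7-methyl-2-methylidenebicyclo[3.1.1]heptane-6-carbonitrile (C7 epimers)
Conditions: TosMIC, KOtBu, DME/t-BuOH, 0 → 40 °C
Reagents that add atoms: p-toluenesulfonylmethyl isocyanide Cc1ccc(cc1)S(=O)(=O)C[N+]#[C-]
Why: van Leusen reductive cyanation of the strained, non-enolisable cyclobutanone turns the carbonyl carbon C7 into a CH that carries the future C6, while the ethynyl group keeps the second acetyl masked.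

Step 8
Reactants: 11 4-[(tert-butyldimethylsilyl)oxy]-7-ethynyl-7-methyl-2-methylidenebicyclo[3.1.1]heptane-6-carbonitrile
Product: 12 1-{4-[(tert-butyldimethylsilyl)oxy]-7-ethynyl-7-methyl-2-methylidenebicyclo[3.1.1]heptan-6-yl}ethan-1-one (C7 epimers)
Conditions: MeLi (3 equiv), Et2O, −78 → 0 °C; then 1 M aq HCl, 0 °C
Reagents that add atoms: methyllithium [Li]C; water O
Why: Addition of MeLi to the nitrile (the lithium acetylide formed first is inert) and hydrolysis of the imine should give the methyl ketone, which supplies C6 and one of its methyl groups.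

Step 9
Reactants: 12 1-{4-[(tert-butyldimethylsilyl)oxy]-7-ethynyl-7-methyl-2-methylidenebicyclo[3.1.1]heptan-6-yl}ethan-1-one
Product: 14 10-[(tert-butyldimethylsilyl)oxy]-2,5-dimethyl-8-methylidenetricyclo[4.4.0.0^2,7]dec-4-en-3-one, via diketone 13 (not isolated)
Conditions: Ph3PAuCl (2 mol %), AgOTf (2 mol %), H2O (5 equiv), 1,4-dioxane, 70 °C; then KOH, MeOH, 50 °C
Reagents that add atoms: water O
Why: Markovnikov gold-catalysed hydration of the terminal alkyne unmasks the acetyl group on C2, and base then epimerises C7 and drives the aldol condensation of the C3-acetyl enolate onto the less hindered C6 carbonyl across the cis-1,3 positions of the cyclobutane, which closes ring B as a six-membered β-methyl enone (a 6-enolexo aldol closure) and locks C7.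

Step 10
Reactants: 14 10-[(tert-butyldimethylsilyl)oxy]-2,5-dimethyl-8-methylidenetricyclo[4.4.0.0^2,7]dec-4-en-3-one
Product: 15 10-[(tert-butyldimethylsilyl)oxy]-2,5,8-trimethyltricyclo[4.4.0.0^2,7]dec-4-en-3-one
Conditions: H2 (1 atm), RhCl(PPh3)3 (5 mol %), benzene, 20 °C
Reagents that add atoms: none
Why: Homogeneous hydrogenation should reduce only the 1,1-disubstituted exocyclic alkene (the trisubstituted enone is inert to this catalyst) from the face of ring A turned away from the methyl-bearing C2 bridge, as β-pinene gives cis-pinane, which sets C9.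

Step 11
Reactants: 15 10-[(tert-butyldimethylsilyl)oxy]-2,5,8-trimethyltricyclo[4.4.0.0^2,7]dec-4-en-3-one
Product: 16 tert-butyldimethyl({2,5,5,8-tetramethyl-3-[(trimethylsilyl)oxy]tricyclo[4.4.0.0^2,7]dec-3-en-10-yl}oxy)silane
Conditions: Me2CuLi (from MeLi and CuI), TMSCl, THF/Et2O, −78 → 0 °C; Et3N, then aq NaHCO3
Reagents that add atoms: lithium dimethylcuprate [Li+].C[Cu-]C; chlorotrimethylsilane C[Si](C)(C)Cl
Why: Cuprate conjugate addition to the β-methyl enone (the behaviour of verbenone) creates the quaternary C6 next to the cyclobutane, and silylation of the enolate gives the C3=C5 enol ether regiospecifically.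

Step 12
Reactants: 16 tert-butyldimethyl({2,5,5,8-tetramethyl-3-[(trimethylsilyl)oxy]tricyclo[4.4.0.0^2,7]dec-3-en-10-yl}oxy)silane
Product: 17 tert-butyldimethyl({2,5,5,8-tetramethyl-3-[(trimethylsilyl)oxy]-3,4-methanotricyclo[4.4.0.0^2,7]decan-10-yl}oxy)silane (siloxycyclopropane C3–C4–C5 in the plan numbering)
Conditions: Et2Zn, CH2I2, CH2Cl2, 0 → 20 °C
Reagents that add atoms: diiodomethane ICI
Why: Simmons–Smith cyclopropanation (Et2Zn/CH2I2 variant) of the electron-rich silyl enol ether brings in C4 as the apex of a siloxycyclopropane.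

Step 13
Reactants: 17 tert-butyldimethyl({2,5,5,8-tetramethyl-3-[(trimethylsilyl)oxy]-3,4-methanotricyclo[4.4.0.0^2,7]decan-10-yl}oxy)silane
Product: 19 11-[(tert-butyldimethylsilyl)oxy]-2,6,6,9-tetramethyltricyclo[5.4.0.0^2,8]undec-4-en-3-one, via β-chloro ketone 18 (not isolated)
Conditions: FeCl3 (2.2 equiv), DMF, 0 → 20 °C; then NaOAc, MeOH, 65 °C
Reagents that add atoms: none
Why: Trivalent iron oxidises the siloxycyclopropane (with loss of Me3SiCl) to a cyclopropyloxy radical or its iron alkoxide equivalent, whose β-scission breaks the internal C3–C5 bond shared by the three- and six-membered rings, so that ring B grows from six to seven atoms with C4 inside it; the secondary C5 radical takes chlorine from a second FeCl3 to give β-chloro ketone 18, and acetate then removes HCl by E1cB elimination to the enone. The closest known reaction type is the Ito–Saegusa FeCl3 ring enlargement of 1-siloxybicyclo[n.1.0]alkanes to cycloalk-2-enones, here a 1-siloxybicyclo[4.1.0]heptane going to a cyclohept-2-enone. No ring is closed: the seven-membered ring arises by fragmentation of the fusion bond, and the cyclobutane and ring A should be untouched because the C5 radical is separated from the four-membered ring by the quaternary C6. No stereocentre is created, since the two cyclopropane centres C3 and C5 become trigonal. The selectivity needed is cleavage of the internal C3–C5 bond and not of the external C3–C4 bond or of C2–C3; only the internal scission gives a secondary radical with full release of cyclopropane strain, and the position of the cyclopropane was fixed in step 11 because the quaternary C2 leaves C5 as the only enolisable side of the C3 ketone.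

Step 14
Reactants: 19 11-[(tert-butyldimethylsilyl)oxy]-2,6,6,9-tetramethyltricyclo[5.4.0.0^2,8]undec-4-en-3-one
Product: 20 11-[(tert-butyldimethylsilyl)oxy]-2,6,6,9-tetramethyltricyclo[5.4.0.0^2,8]undec-4-en-3-ol (3-hydroxyl on the C1 side of ring B)
Conditions: (S)-1-methyl-3,3-diphenyltetrahydro-1H,3H-pyrrolo[1,2-c][1,3,2]oxazaborole (20 mol %), BH3·SMe2, THF, −30 °C; MeOH
Reagents that add atoms: none
Why: Corey–Bakshi–Shibata 1,2-reduction under reagent control is chosen because the two faces of the C3 carbonyl differ only through remote groups of ring A; with the quaternary C2 as the large and the vinyl carbon C4 as the small substituent, the (S)-catalyst should deliver hydride to the face turned toward C8 and so set C3.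

Step 15
Reactants: 20 11-[(tert-butyldimethylsilyl)oxy]-2,6,6,9-tetramethyltricyclo[5.4.0.0^2,8]undec-4-en-3-ol
Product: 21 11-[(tert-butyldimethylsilyl)oxy]-2,6,6,9-tetramethyltricyclo[5.4.0.0^2,8]undec-4-en-3-yl (Z)-2-methylbut-2-enoate
Conditions: LiN(SiMe3)2, THF, −78 °C; (Z)-2-methylbut-2-enoic anhydride, −78 → 0 °C
Reagents that add atoms: (Z)-2-methylbut-2-enoic anhydride C/C=C(/C)C(=O)OC(=O)/C(C)=C\C
Why: Acylation of the lithium alkoxide with angelic anhydride at low temperature should esterify the hindered allylic alcohol without Z to E isomerisation of the angelate.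

Step 16
Reactants: 21 11-[(tert-butyldimethylsilyl)oxy]-2,6,6,9-tetramethyltricyclo[5.4.0.0^2,8]undec-4-en-3-yl (Z)-2-methylbut-2-enoate
Product: 22 11-hydroxy-2,6,6,9-tetramethyltricyclo[5.4.0.0^2,8]undec-4-en-3-yl (Z)-2-methylbut-2-enoate
Conditions: HF·pyridine, THF/pyridine, 0 → 20 °C
Reagents that add atoms: none
Why: Fluoride cleavage of the secondary silyl ether should leave the ester and both alkenes untouched.

Step 17
Reactants: 22 11-hydroxy-2,6,6,9-tetramethyltricyclo[5.4.0.0^2,8]undec-4-en-3-yl (Z)-2-methylbut-2-enoate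
Product: 23 2,6,6,9-tetramethyl-11-oxotricyclo[5.4.0.0^2,8]undec-4-en-3-yl (Z)-2-methylbut-2-enoate
Conditions: Dess–Martin periodinane, CH2Cl2, 20 °C
Reagents that add atoms: none
Why: Dess–Martin oxidation of the only free alcohol gives the ring A ketone and removes the temporary C11 stereocentre; C1 is a bridgehead and C9 is not α to the carbonyl, so nothing can epimerise.

Step 18
Reactants: 23 2,6,6,9-tetramethyl-11-oxotricyclo[5.4.0.0^2,8]undec-4-en-3-yl (Z)-2-methylbut-2-enoate
Product: 24 4,5-dihydroxy-2,6,6,9-tetramethyl-11-oxotricyclo[5.4.0.0^2,8]undecan-3-yl (Z)-2-methylbut-2-enoate (4- and 5-hydroxyls cis to each other and trans to the 3-ester)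
Conditions: OsO4 (5 mol %), N-methylmorpholine N-oxide, acetone/H2O, 0 → 20 °C
Reagents that add atoms: N-methylmorpholine N-oxide C[N+]1([O-])CCOCC1; water O (both oxygen atoms are delivered through catalytic osmium tetroxide O=[Os](=O)(=O)=O)
Why: Upjohn syn-dihydroxylation should take place at the cis-disubstituted ring alkene, faster than at the electron-poor trisubstituted angelate, and on the face opposite the allylic C3 acyloxy group (the anti rule for osmylation next to an allylic oxygen), which sets C4 and C5.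

Step 19
Reactants: 24 4,5-dihydroxy-2,6,6,9-tetramethyl-11-oxotricyclo[5.4.0.0^2,8]undecan-3-yl (Z)-2-methylbut-2-enoate
Product: 25 (1R,2R,3S,4S,5S,7S,8S,9S)-5-hydroxy-2,6,6,9-tetramethyl-3-{[(2Z)-2-methylbut-2-enoyl]oxy}-11-oxotricyclo[5.4.0.0^2,8]undecan-4-yl 3-methylbutanoate (CNP0323312.1; plan numbering)
Conditions: (iPrCH2CO)2O (1.1 equiv), 4-(dimethylamino)pyridine (cat.), pyridine, CH2Cl2, −20 → 0 °C
Reagents that add atoms: 3-methylbutanoic anhydride CC(C)CC(=O)OC(=O)CC(C)C
Why: Acyl transfer should occur at the C4 hydroxyl, while the C5 hydroxyl, neopentylic next to the gem-dimethyl carbon C6, stays free.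

**Compound list**

1 | (E)-3-methylpent-2-en-4-yn-1-ol | C#C/C(C)=C/CO | starting material
2 | (E)-3-methylpent-2-en-4-ynal | C#C/C(C)=C/C=O | intermediate
3 | methyl 3-methylbut-2-enoate | COC(=O)C=C(C)C | starting material
4 | tert-butyl[(1-methoxy-3-methylbuta-1,3-dien-1-yl)oxy]dimethylsilane (ketene acetal geometry immaterial) | C=C(C)C=C(OC)O[Si](C)(C)C(C)(C)C | intermediate
5 | methyl (5S,2E,6E)-5-hydroxy-3,7-dimethylnona-2,6-dien-8-ynoate | COC(=O)/C=C(\C)C[C@H](O)/C=C(\C)C#C | intermediate
6 | methyl (5S,2E,6E)-5-[(tert-butyldimethylsilyl)oxy]-3,7-dimethylnona-2,6-dien-8-ynoate | COC(=O)/C=C(\C)C[C@H](O[Si](C)(C)C(C)(C)C)/C=C(\C)C#C | intermediate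
7 | (5S,2E,6E)-5-[(tert-butyldimethylsilyl)oxy]-3,7-dimethylnona-2,6-dien-8-ynoic acid | OC(=O)/C=C(\C)C[C@H](O[Si](C)(C)C(C)(C)C)/C=C(\C)C#C | intermediate
8 | (5S,2E,6E)-5-[(tert-butyldimethylsilyl)oxy]-3,7-dimethylnona-2,6-dien-8-ynoyl chloride (not isolated) | ClC(=O)/C=C(\C)C[C@H](O[Si](C)(C)C(C)(C)C)/C=C(\C)C#C | intermediate
9 | (5S,6E)-5-[(tert-butyldimethylsilyl)oxy]-7-methyl-3-methylidenenona-1,6-dien-8-yn-1-one, the vinylketene (not isolated) | O=C=CC(=C)C[C@H](O[Si](C)(C)C(C)(C)C)/C=C(\C)C#C | intermediate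
10 | 4-[(tert-butyldimethylsilyl)oxy]-7-ethynyl-7-methyl-2-methylidenebicyclo[3.1.1]heptan-6-one (7-methyl syn and 7-ethynyl anti to the C2–C4 bridge; silyloxy on the side of the carbonyl bridge) | O=C1[C@@H]2C(=C)C[C@H](O[Si](C)(C)C(C)(C)C)[C@H]1[C@]2(C)C#C | intermediate
11 | 4-[(tert-butyldimethylsilyl)oxy]-7-ethynyl-7-methyl-2-methylidenebicyclo[3.1.1]heptane-6-carbonitrile (epimers at the nitrile-bearing carbon) | N#CC1[C@@H]2C(=C)C[C@H](O[Si](C)(C)C(C)(C)C)[C@H]1[C@]2(C)C#C | intermediate
12 | 1-{4-[(tert-butyldimethylsilyl)oxy]-7-ethynyl-7-methyl-2-methylidenebicyclo[3.1.1]heptan-6-yl}ethan-1-one (epimers at the acetyl-bearing carbon) | CC(=O)C1[C@@H]2C(=C)C[C@H](O[Si](C)(C)C(C)(C)C)[C@H]1[C@]2(C)C#C | intermediate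
13 | 1,1'-{4-[(tert-butyldimethylsilyl)oxy]-7-methyl-2-methylidenebicyclo[3.1.1]heptane-6,7-diyl}di(ethan-1-one) (not isolated) | CC(=O)C1[C@@H]2C(=C)C[C@H](O[Si](C)(C)C(C)(C)C)[C@H]1[C@]2(C)C(C)=O | intermediate
14 | 10-[(tert-butyldimethylsilyl)oxy]-2,5-dimethyl-8-methylidenetricyclo[4.4.0.0^2,7]dec-4-en-3-one (silyloxy on the side of C6) | O=C1C=C(C)[C@H]2[C@@H]3C(=C)C[C@H](O[Si](C)(C)C(C)(C)C)[C@H]2[C@@]31C | intermediate
15 | 10-[(tert-butyldimethylsilyl)oxy]-2,5,8-trimethyltricyclo[4.4.0.0^2,7]dec-4-en-3-one (8-methyl syn to the C2 bridge) | O=C1C=C(C)[C@H]2[C@@H]3[C@@H](C)C[C@H](O[Si](C)(C)C(C)(C)C)[C@H]2[C@@]31C | intermediate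
16 | tert-butyldimethyl({2,5,5,8-tetramethyl-3-[(trimethylsilyl)oxy]tricyclo[4.4.0.0^2,7]dec-3-en-10-yl}oxy)silane | C[Si](C)(C)OC1=CC(C)(C)[C@H]2[C@@H]3[C@@H](C)C[C@H](O[Si](C)(C)C(C)(C)C)[C@H]2[C@@]31C | intermediate
17 | tert-butyldimethyl({2,5,5,8-tetramethyl-3-[(trimethylsilyl)oxy]-3,4-methanotricyclo[4.4.0.0^2,7]decan-10-yl}oxy)silane (cyclopropane face undefined) | C[Si](C)(C)OC15CC1C(C)(C)[C@H]2[C@@H]3[C@@H](C)C[C@H](O[Si](C)(C)C(C)(C)C)[C@H]2[C@@]35C | intermediate
18 | 11-[(tert-butyldimethylsilyl)oxy]-5-chloro-2,6,6,9-tetramethyltricyclo[5.4.0.0^2,8]undecan-3-one (not isolated; C5 undefined) | O=C1CC(Cl)C(C)(C)[C@H]2[C@@H]3[C@@H](C)C[C@H](O[Si](C)(C)C(C)(C)C)[C@H]2[C@@]31C | intermediate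
19 | 11-[(tert-butyldimethylsilyl)oxy]-2,6,6,9-tetramethyltricyclo[5.4.0.0^2,8]undec-4-en-3-one | O=C1C=CC(C)(C)[C@H]2[C@@H]3[C@@H](C)C[C@H](O[Si](C)(C)C(C)(C)C)[C@H]2[C@@]31C | intermediate
20 | 11-[(tert-butyldimethylsilyl)oxy]-2,6,6,9-tetramethyltricyclo[5.4.0.0^2,8]undec-4-en-3-ol (3-hydroxyl on the C1 side) | O[C@@H]1C=CC(C)(C)[C@H]2[C@@H]3[C@@H](C)C[C@H](O[Si](C)(C)C(C)(C)C)[C@H]2[C@@]31C | intermediate
21 | 11-[(tert-butyldimethylsilyl)oxy]-2,6,6,9-tetramethyltricyclo[5.4.0.0^2,8]undec-4-en-3-yl (Z)-2-methylbut-2-enoate | C/C=C(/C)C(=O)O[C@@H]1C=CC(C)(C)[C@H]2[C@@H]3[C@@H](C)C[C@H](O[Si](C)(C)C(C)(C)C)[C@H]2[C@@]31C | intermediate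
22 | 11-hydroxy-2,6,6,9-tetramethyltricyclo[5.4.0.0^2,8]undec-4-en-3-yl (Z)-2-methylbut-2-enoate | C/C=C(/C)C(=O)O[C@@H]1C=CC(C)(C)[C@H]2[C@@H]3[C@@H](C)C[C@H](O)[C@H]2[C@@]31C | intermediate
23 | 2,6,6,9-tetramethyl-11-oxotricyclo[5.4.0.0^2,8]undec-4-en-3-yl (Z)-2-methylbut-2-enoate | C/C=C(/C)C(=O)O[C@@H]1C=CC(C)(C)[C@H]2[C@@H]3[C@@H](C)CC(=O)[C@H]2[C@@]31C | intermediate
24 | 4,5-dihydroxy-2,6,6,9-tetramethyl-11-oxotricyclo[5.4.0.0^2,8]undecan-3-yl (Z)-2-methylbut-2-enoate | C/C=C(/C)C(=O)O[C@@H]1[C@@H](O)[C@@H](O)C(C)(C)[C@H]2[C@@H]3[C@@H](C)CC(=O)[C@H]2[C@@]31C | intermediate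
25 | (1R,2R,3S,4S,5S,7S,8S,9S)-5-hydroxy-2,6,6,9-tetramethyl-3-{[(2Z)-2-methylbut-2-enoyl]oxy}-11-oxotricyclo[5.4.0.0^2,8]undecan-4-yl 3-methylbutanoate (CNP0323312.1) | C/C=C(/C)C(=O)O[C@@H]1[C@@H](OC(=O)CC(C)C)[C@@H](O)C(C)(C)[C@H]2[C@@H]3[C@@H](C)CC(=O)[C@H]2[C@@]31C | target

**Step count and risks**

Total step count: 19. Longest linear sequence: 18 steps (from 1 through steps 1 and 3–19, or from 3 through steps 2–19).

Steps most likely to fail:

Step 6 (ketene cycloaddition). Three processes may go wrong: deprotonation at the chain methylene instead of the methyl group, followed by β-elimination of the silanolate; oligomerisation of the ketene; and incomplete control of the alkene face by the C11 centre. The fallback makes the same ketene by α-dehydrochlorination of a regiodefined β,γ-unsaturated acid chloride at lower temperature. It sets out from 6: deconjugation with LiN(iPr)2 (2.2 equiv) in THF/DMPU at −78 °C and kinetic protonation with AcOH should give methyl (5S,6E)-5-[(tert-butyldimethylsilyl)oxy]-7-methyl-3-methylidenenon-6-en-8-ynoate F1. Hydrolysis with LiOH at 0 °C should give (5S,6E)-5-[(tert-butyldimethylsilyl)oxy]-7-methyl-3-methylidenenon-6-en-8-ynoic acid F2, and (COCl)2 the acid chloride (5S,6E)-5-[(tert-butyldimethylsilyl)oxy]-7-methyl-3-methylidenenon-6-en-8-ynoyl chloride F3. Et3N in toluene at 40–80 °C then forms vinylketene 9 directly, and the route is rejoined at 10.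

Step 14 (C3 reduction). Hydride delivery to the hindered, nearly symmetric enone may show poor or reversed facial discrimination. The fallback gives up reagent control in favour of separation and recycling. It sets out from 19: Luche reduction (NaBH4, CeCl3, MeOH, −78 °C) should give 20 together with its C3 epimer, 11-[(tert-butyldimethylsilyl)oxy]-2,6,6,9-tetramethyltricyclo[5.4.0.0^2,8]undec-4-en-3-ol with the hydroxyl on the C8 side F4. After chromatographic separation F4 is oxidised back to 19 with MnO2 and recycled; the route is rejoined at 20.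

Step 18 (dihydroxylation). Osmylation of the angelate double bond may compete, and the anti selectivity may erode with an allylic ester instead of an alcohol. The fallback dihydroxylates before the angelate is present and masks the cis-diol. It sets out from 20: OsO4/N-methylmorpholine N-oxide should give 11-[(tert-butyldimethylsilyl)oxy]-2,6,6,9-tetramethyltricyclo[5.4.0.0^2,8]undecane-3,4,5-triol F5. 2,2-Dimethoxypropane with pyridinium p-toluenesulfonate should give the 4,5-O-isopropylidene derivative with free 3-hydroxyl F6. LiN(SiMe3)2 and angelic anhydride give its 3-O-angelate F7; HF·pyridine gives the 11-hydroxy 4,5-O-isopropylidene 3-O-angelate F8; Dess–Martin periodinane gives the 11-oxo 4,5-O-isopropylidene 3-O-angelate F9. Aqueous AcOH (80 %, 40 °C) removes the acetonide, and the route is rejoined at 24.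

Further compounds
F1 | step 6 | methyl (5S,6E)-5-[(tert-butyldimethylsilyl)oxy]-7-methyl-3-methylidenenon-6-en-8-ynoate | COC(=O)CC(=C)C[C@H](O[Si](C)(C)C(C)(C)C)/C=C(\C)C#C
F2 | step 6 | (5S,6E)-5-[(tert-butyldimethylsilyl)oxy]-7-methyl-3-methylidenenon-6-en-8-ynoic acid | OC(=O)CC(=C)C[C@H](O[Si](C)(C)C(C)(C)C)/C=C(\C)C#C
F3 | step 6 | (5S,6E)-5-[(tert-butyldimethylsilyl)oxy]-7-methyl-3-methylidenenon-6-en-8-ynoyl chloride | ClC(=O)CC(=C)C[C@H](O[Si](C)(C)C(C)(C)C)/C=C(\C)C#C
F4 | step 14 | 11-[(tert-butyldimethylsilyl)oxy]-2,6,6,9-tetramethyltricyclo[5.4.0.0^2,8]undec-4-en-3-ol, C3 epimer of 20 | O[C@H]1C=CC(C)(C)[C@H]2[C@@H]3[C@@H](C)C[C@H](O[Si](C)(C)C(C)(C)C)[C@H]2[C@@]31C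
F5 | step 18 | 11-[(tert-butyldimethylsilyl)oxy]-2,6,6,9-tetramethyltricyclo[5.4.0.0^2,8]undecane-3,4,5-triol | O[C@@H]1[C@@H](O)[C@@H](O)C(C)(C)[C@H]2[C@@H]3[C@@H](C)C[C@H](O[Si](C)(C)C(C)(C)C)[C@H]2[C@@]31C
F6 | step 18 | 4,5-O-isopropylidene derivative of F5 with free 3-hydroxyl | O[C@@H]1[C@H]4OC(C)(C)O[C@H]4C(C)(C)[C@H]2[C@@H]3[C@@H](C)C[C@H](O[Si](C)(C)C(C)(C)C)[C@H]2[C@@]31C
F7 | step 18 | 3-O-[(Z)-2-methylbut-2-enoyl] derivative of F6 | C/C=C(/C)C(=O)O[C@@H]1[C@H]4OC(C)(C)O[C@H]4C(C)(C)[C@H]2[C@@H]3[C@@H](C)C[C@H](O[Si](C)(C)C(C)(C)C)[C@H]2[C@@]31C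
F8 | step 18 | 11-hydroxy 4,5-O-isopropylidene 3-O-angelate | C/C=C(/C)C(=O)O[C@@H]1[C@H]4OC(C)(C)O[C@H]4C(C)(C)[C@H]2[C@@H]3[C@@H](C)C[C@H](O)[C@H]2[C@@]31C
F9 | step 18 | 11-oxo 4,5-O-isopropylidene 3-O-angelate | C/C=C(/C)C(=O)O[C@@H]1[C@H]4OC(C)(C)O[C@H]4C(C)(C)[C@H]2[C@@H]3[C@@H](C)CC(=O)[C@H]2[C@@]31C
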